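Each C ring is disconnected at C2–C3. C3 lies next to the C4 ketone and can be generated as a rhodium ketocarbene, whereas C2 is bound to O1 and benzylic to ring B, so the precursor only needs an O1–CH2–aryl ether whose C–H bond is doubly activated. Applied to both halves, this leads back to a twofold-symmetric, fully silylated 6,6''-linked biaryl bis(diazomethyl ketone) in which only O1 and O1'', para to the biaryl bond, carry 4-silyloxybenzyl groups. One operation with a chiral dirhodium tetracarboxylate should insert both carbenes into one enantiotopic benzylic hydrogen each, closing rings C and C'' and setting C2 and C2''. Acid-buffered fluoride then unmasks the six phenols.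

Key step: step 11

Assumption 1: the target string leaves the 6,6'' biaryl axis unassigned, so the axis is treated as not stereodefined; the silylated intermediates may be atropisomer mixtures and are carried on together.

Assumption 2: the route is written for the enantiomer of the prolinate catalyst that delivers the 2S series.

Step 1
Reactants: 1 1,3-dimethoxybenzene (two equivalents, one for each aryl ring of the biaryl)
Product: 3 2,2',6,6'-tetramethoxybiphenyl, via 2,6-dimethoxyphenyllithium 2 (not isolated)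
Conditions: n-BuLi, THF, 0 °C to rt; then anhydrous FeCl3, −78 °C to rt
Reagents that add atoms: 1,3-dimethoxybenzene (second equivalent of 1), COc1cccc(OC)c1
Why: Directed ortho-lithiation between the two methoxy groups, then oxidative homocoupling of two aryllithium units by FeCl3 (trivalent iron as one-electron oxidant), is a known entry to tetra-ortho-alkoxy biaryls.

Step 2
Reactants: 3 2,2',6,6'-tetramethoxybiphenyl
Product: 4 biphenyl-2,2',6,6'-tetrol
Conditions: BBr3, CH2Cl2, −78 °C to rt; aqueous work-up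
Reagents that add atoms: none
Why: Lewis-acid cleavage of aryl methyl ethers with BBr3 is safe here because the biaryl carries no other functional group.

Step 3
Reactants: 4 biphenyl-2,2',6,6'-tetrol
Product: 5 2,2',6,6'-tetrakis(triisopropylsilyloxy)biphenyl
Conditions: TIPSOTf, 2,6-lutidine, CH2Cl2, 0 °C to rt
Reagents that add atoms: triisopropylsilyl trifluoromethanesulfonate, CC(C)[Si](OS(=O)(=O)C(F)(F)F)(C(C)C)C(C)C
Why: Phenol silylation with a silyl triflate and a hindered base installs the final O5/O7 protection at the outset, and TIPS is chosen because it has no activated C–H within reach of the later carbene, resists base and O-to-O migration in steps 5, 8 and 10, and shields O5.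

Step 4
Reactants: 5 2,2',6,6'-tetrakis(triisopropylsilyloxy)biphenyl
Product: 7 2,2',6,6'-tetrakis(triisopropylsilyloxy)biphenyl-4,4'-diol, via 4,4'-bis(pinacolboronate) 6 (not isolated)
Conditions: [Ir(OMe)(cod)]2 (cat.), 4,4'-di-tert-butyl-2,2'-bipyridine, B2pin2, THF, 80 °C; then NaBO3·4H2O, THF/H2O, rt
Reagents that add atoms: sodium perborate, [Na+].[Na+].O[B-]1(O)OO[B-](O)(O)OO1
Why: Sterically controlled iridium-catalysed C–H borylation (Hartwig–Miyaura type) should pick the only C–H without an ortho substituent, C4/C4' para to the biaryl bond, and perborate oxidation of the C–B bonds then gives the two phenols that become O1 and O1''.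

Step 5
Reactants: 7 2,2',6,6'-tetrakis(triisopropylsilyloxy)biphenyl-4,4'-diol
Product: 9 4,4'-dihydroxy-2,2',6,6'-tetrakis(triisopropylsilyloxy)biphenyl-3,3'-dicarbaldehyde, via bis(hydroxymethyl) diol 8 (not isolated)
Conditions: anhydrous MgCl2, Et3N, (CH2O)n, MeCN, reflux
Reagents that add atoms: formaldehyde (as paraformaldehyde), C=O
Why: In the magnesium-mediated ortho-formylation of phenols (Casnati–Skattebøl reaction) the magnesium phenoxide delivers formaldehyde to the ortho carbon (para is blocked by the biaryl bond), a second formaldehyde oxidises the hydroxymethyl group by hydride transfer, and the deactivated product phenoxide should stop at one formyl group per ring.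

Step 6
Reactants: 10 4-[(tert-butyldimethylsilyl)oxy]benzaldehyde
Product: 11 4-[(tert-butyldimethylsilyl)oxy]benzyl alcohol
Conditions: NaBH4, MeOH/THF, 0 °C
Reagents that add atoms: none
Why: Borohydride reduction of an aromatic aldehyde leaves the aryl silyl ether untouched at 0 °C.

Step 7
Reactants: 9 4,4'-dihydroxy-2,2',6,6'-tetrakis(triisopropylsilyloxy)biphenyl-3,3'-dicarbaldehyde; 11 4-[(tert-butyldimethylsilyl)oxy]benzyl alcohol (two equivalents, one for each phenol)
Product: 12 4,4'-bis{[4-(tert-butyldimethylsilyloxy)benzyl]oxy}-2,2',6,6'-tetrakis(triisopropylsilyloxy)biphenyl-3,3'-dicarbaldehyde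
Conditions: PPh3, DIAD, THF, 0 °C to rt
Reagents that add atoms: {4-[(tert-butyldimethylsilyl)oxy]phenyl}methanol (second equivalent of 11), OCc1ccc(O[Si](C)(C)C(C)(C)C)cc1
Why: Twofold Mitsunobu etherification (one molecule of 11 per phenol) of the acidic salicylaldehyde-type phenols with a primary benzylic alcohol is neutral, so it needs neither a carbonate base that could attack silyl ethers nor a quinone-methide-prone benzyl halide.

Step 8
Reactants: 12 bis(4-silyloxybenzyl ether) dialdehyde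
Product: 13 bis(1-hydroxyethyl) compound, 1,1'-[4,4'-bis{[4-(tert-butyldimethylsilyloxy)benzyl]oxy}-2,2',6,6'-tetrakis(triisopropylsilyloxy)biphenyl-3,3'-diyl]bis(ethan-1-ol), mixture of diastereomers
Conditions: MeMgBr, THF, −78 °C to −40 °C; aqueous quench
Reagents that add atoms: methylmagnesium bromide, C[Mg]Br
Why: Grignard 1,2-addition to the aryl aldehydes at low temperature, where the bulky TIPS group next to the magnesium alkoxide should not migrate; the carbinol configuration is irrelevant because it is oxidised next.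

Step 9
Reactants: 13 bis(1-hydroxyethyl) compound
Product: 14 bis(methyl ketone), 1,1'-[4,4'-bis{[4-(tert-butyldimethylsilyloxy)benzyl]oxy}-2,2',6,6'-tetrakis(triisopropylsilyloxy)biphenyl-3,3'-diyl]bis(ethan-1-one)
Conditions: Dess–Martin periodinane, NaHCO3, CH2Cl2, rt
Reagents that add atoms: none
Why: Dess–Martin oxidation of the secondary benzylic alcohols under bicarbonate buffering spares the acid-labile benzyl ethers and all silyl ethers.

Step 10
Reactants: 14 bis(methyl ketone)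
Product: 16 bis(diazomethyl ketone), 1,1'-[4,4'-bis{[4-(tert-butyldimethylsilyloxy)benzyl]oxy}-2,2',6,6'-tetrakis(triisopropylsilyloxy)biphenyl-3,3'-diyl]bis(2-diazoethan-1-one), via bis(trifluoroacetyl) diketone 15 (not isolated)
Conditions: LiN(SiMe3)2, THF, −78 °C; CF3CO2CH2CF3; AcOH quench, aqueous wash; then 4-acetamidobenzenesulfonyl azide, Et3N, H2O, MeCN/THF, rt
Reagents that add atoms: 4-acetamidobenzenesulfonyl azide, CC(=O)Nc1ccc(S(=O)(=O)N=[N+]=[N-])cc1
Why: In this detrifluoroacetylative (Regitz-type) diazo transfer, kinetic enolate formation and Claisen-type trifluoroacetylation activate each methyl ketone, and the sulfonyl azide then delivers N2 while the trifluoroacetyl group leaves on the sulfonamide, so no strong acid or acid chloride touches the benzyl ethers.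

Step 11
Reactants: 16 bis(diazomethyl ketone)
Product: 17 (2S,2''S)-4',4'''-bis-O-(tert-butyldimethylsilyl)-5,5'',7,7''-tetrakis-O-(triisopropylsilyl)succedaneaflavanone
Conditions: Rh2(DOSP)4 {dirhodium tetrakis[N-(4-dodecylphenylsulfonyl)prolinate], 2 mol% per diazo group} of the handedness that gives (2S,2''S)-17, hexane, 0 °C to rt, slow addition of 16 at high dilution
Reagents that add atoms: none
Why: Each diazoketone loses N2 at the divalent rhodium dimer to give an electrophilic ketocarbene at C3 (C3''), which inserts in a concerted, asynchronous, hydride-transfer-like three-centre step into one benzylic C–H of the O1–CH2–aryl group, forming C2–C3 (C2''–C3'') with retention at carbon. The closest known reaction type is the enantioselective chroman-4-one synthesis from ortho-alkoxyaryl diazoketones with chiral dirhodium arylsulfonylprolinates. Rings C and C'' each close by 1,6-C–H insertion through a six-membered transition state (carbene carbon, C4, C4a, C8a, O1, C2), the five-membered alternative having only O1 itself to offer. C2 and C2'' are set by the chiral carboxylate pocket, which selects one of the two enantiotopic hydrogens at each OCH2 group, and because the two insertions are independent most stereo-errors should end in the separable (2R,2''S) diastereomer (statistical amplification of the 2S,2''S product). The step needs chemoselectivity for C–H insertion over oxonium ylide formation and regioselectivity for O1: O1 is a weakly basic vinylogous-ester oxygen whose CH2 is activated by the 4-silyloxyphenyl ring, O5 is buried under TIPS with no C–H within six-membered reach, and no other oxygen carries a benzyl group. Slow addition in a hydrocarbon solvent, in which the lipophilic substrate is soluble, should suppress carbene–diazo coupling.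

Step 12
Reactants: 17 hexasilyl succedaneaflavanone
Product: 18 succedaneaflavanone, (2S,2''S)-6,6''-binaringenin
Conditions: HF·pyridine, pyridine, THF, 0 °C to rt
Reagents that add atoms: none
Why: Fluoride cleavage of the six aryl silyl ethers in an acidic medium keeps every phenol protonated, so neither the C3 enolate nor the 4'-phenoxide that could open ring C and epimerise C2 is formed.

Compound list

1 | 1,3-dimethoxybenzene | COc1cccc(OC)c1 | starting material
2 | 2,6-dimethoxyphenyllithium (formed in situ) | [Li]c1c(OC)cccc1OC | intermediate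
3 | 2,2',6,6'-tetramethoxy-1,1'-biphenyl | COc1cccc(OC)c1-c1c(OC)cccc1OC | intermediate
4 | [1,1'-biphenyl]-2,2',6,6'-tetrol | Oc1cccc(O)c1-c1c(O)cccc1O | intermediate
5 | 2,2',6,6'-tetrakis[(triisopropylsilyl)oxy]-1,1'-biphenyl | CC(C)[Si](C(C)C)(C(C)C)Oc1cccc(O[Si](C(C)C)(C(C)C)C(C)C)c1-c1c(O[Si](C(C)C)(C(C)C)C(C)C)cccc1O[Si](C(C)C)(C(C)C)C(C)C | intermediate
6 | 4,4'-bis(4,4,5,5-tetramethyl-1,3,2-dioxaborolan-2-yl)-2,2',6,6'-tetrakis[(triisopropylsilyl)oxy]-1,1'-biphenyl (formed in situ) | CC(C)[Si](C(C)C)(C(C)C)Oc1cc(B2OC(C)(C)C(C)(C)O2)cc(O[Si](C(C)C)(C(C)C)C(C)C)c1-c1c(O[Si](C(C)C)(C(C)C)C(C)C)cc(B2OC(C)(C)C(C)(C)O2)cc1O[Si](C(C)C)(C(C)C)C(C)C | intermediate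
7 | 2,2',6,6'-tetrakis[(triisopropylsilyl)oxy]-[1,1'-biphenyl]-4,4'-diol | Oc1cc(O[Si](C(C)C)(C(C)C)C(C)C)c(-c2c(O[Si](C(C)C)(C(C)C)C(C)C)cc(O)cc2O[Si](C(C)C)(C(C)C)C(C)C)c(O[Si](C(C)C)(C(C)C)C(C)C)c1 | intermediate
8 | 3,3'-bis(hydroxymethyl)-2,2',6,6'-tetrakis[(triisopropylsilyl)oxy]-[1,1'-biphenyl]-4,4'-diol (formed in situ as its magnesium phenoxide) | OCc1c(O)cc(O[Si](C(C)C)(C(C)C)C(C)C)c(-c2c(O[Si](C(C)C)(C(C)C)C(C)C)cc(O)c(CO)c2O[Si](C(C)C)(C(C)C)C(C)C)c1O[Si](C(C)C)(C(C)C)C(C)C | intermediate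
9 | 4,4'-dihydroxy-2,2',6,6'-tetrakis[(triisopropylsilyl)oxy]-[1,1'-biphenyl]-3,3'-dicarbaldehyde | O=Cc1c(O)cc(O[Si](C(C)C)(C(C)C)C(C)C)c(-c2c(O[Si](C(C)C)(C(C)C)C(C)C)cc(O)c(C=O)c2O[Si](C(C)C)(C(C)C)C(C)C)c1O[Si](C(C)C)(C(C)C)C(C)C | intermediate
10 | 4-[(tert-butyldimethylsilyl)oxy]benzaldehyde | O=Cc1ccc(O[Si](C)(C)C(C)(C)C)cc1 | starting material
11 | {4-[(tert-butyldimethylsilyl)oxy]phenyl}methanol | OCc1ccc(O[Si](C)(C)C(C)(C)C)cc1 | intermediate
12 | 4,4'-bis({4-[(tert-butyldimethylsilyl)oxy]benzyl}oxy)-2,2',6,6'-tetrakis[(triisopropylsilyl)oxy]-[1,1'-biphenyl]-3,3'-dicarbaldehyde | O=Cc1c(OCc2ccc(O[Si](C)(C)C(C)(C)C)cc2)cc(O[Si](C(C)C)(C(C)C)C(C)C)c(-c2c(O[Si](C(C)C)(C(C)C)C(C)C)cc(OCc3ccc(O[Si](C)(C)C(C)(C)C)cc3)c(C=O)c2O[Si](C(C)C)(C(C)C)C(C)C)c1O[Si](C(C)C)(C(C)C)C(C)C | intermediate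
13 | 1,1'-[4,4'-bis({4-[(tert-butyldimethylsilyl)oxy]benzyl}oxy)-2,2',6,6'-tetrakis[(triisopropylsilyl)oxy]-[1,1'-biphenyl]-3,3'-diyl]bis(ethan-1-ol), mixture of diastereomers | CC(O)c1c(OCc2ccc(O[Si](C)(C)C(C)(C)C)cc2)cc(O[Si](C(C)C)(C(C)C)C(C)C)c(-c2c(O[Si](C(C)C)(C(C)C)C(C)C)cc(OCc3ccc(O[Si](C)(C)C(C)(C)C)cc3)c(C(C)O)c2O[Si](C(C)C)(C(C)C)C(C)C)c1O[Si](C(C)C)(C(C)C)C(C)C | intermediate
14 | 1,1'-[4,4'-bis({4-[(tert-butyldimethylsilyl)oxy]benzyl}oxy)-2,2',6,6'-tetrakis[(triisopropylsilyl)oxy]-[1,1'-biphenyl]-3,3'-diyl]bis(ethan-1-one) | CC(=O)c1c(OCc2ccc(O[Si](C)(C)C(C)(C)C)cc2)cc(O[Si](C(C)C)(C(C)C)C(C)C)c(-c2c(O[Si](C(C)C)(C(C)C)C(C)C)cc(OCc3ccc(O[Si](C)(C)C(C)(C)C)cc3)c(C(C)=O)c2O[Si](C(C)C)(C(C)C)C(C)C)c1O[Si](C(C)C)(C(C)C)C(C)C | intermediate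
15 | 1,1'-[4,4'-bis({4-[(tert-butyldimethylsilyl)oxy]benzyl}oxy)-2,2',6,6'-tetrakis[(triisopropylsilyl)oxy]-[1,1'-biphenyl]-3,3'-diyl]bis(4,4,4-trifluorobutane-1,3-dione) (crude, used directly) | O=C(CC(=O)C(F)(F)F)c1c(OCc2ccc(O[Si](C)(C)C(C)(C)C)cc2)cc(O[Si](C(C)C)(C(C)C)C(C)C)c(-c2c(O[Si](C(C)C)(C(C)C)C(C)C)cc(OCc3ccc(O[Si](C)(C)C(C)(C)C)cc3)c(C(=O)CC(=O)C(F)(F)F)c2O[Si](C(C)C)(C(C)C)C(C)C)c1O[Si](C(C)C)(C(C)C)C(C)C | intermediate
16 | 1,1'-[4,4'-bis({4-[(tert-butyldimethylsilyl)oxy]benzyl}oxy)-2,2',6,6'-tetrakis[(triisopropylsilyl)oxy]-[1,1'-biphenyl]-3,3'-diyl]bis(2-diazoethan-1-one) | [N-]=[N+]=CC(=O)c1c(OCc2ccc(O[Si](C)(C)C(C)(C)C)cc2)cc(O[Si](C(C)C)(C(C)C)C(C)C)c(-c2c(O[Si](C(C)C)(C(C)C)C(C)C)cc(OCc3ccc(O[Si](C)(C)C(C)(C)C)cc3)c(C(=O)C=[N+]=[N-])c2O[Si](C(C)C)(C(C)C)C(C)C)c1O[Si](C(C)C)(C(C)C)C(C)C | intermediate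
17 | (2S,2'S)-2,2'-bis{4-[(tert-butyldimethylsilyl)oxy]phenyl}-5,5',7,7'-tetrakis[(triisopropylsilyl)oxy]-2,2',3,3'-tetrahydro-4H,4'H-[6,6'-bichromene]-4,4'-dione | O=C1C[C@@H](c2ccc(O[Si](C)(C)C(C)(C)C)cc2)Oc2cc(O[Si](C(C)C)(C(C)C)C(C)C)c(-c3c(O[Si](C(C)C)(C(C)C)C(C)C)cc4c(c3O[Si](C(C)C)(C(C)C)C(C)C)C(=O)C[C@@H](c3ccc(O[Si](C)(C)C(C)(C)C)cc3)O4)c(O[Si](C(C)C)(C(C)C)C(C)C)c21 | intermediate
18 | succedaneaflavanone, (2S,2'S)-5,5',7,7'-tetrahydroxy-2,2'-bis(4-hydroxyphenyl)-2,2',3,3'-tetrahydro-4H,4'H-[6,6'-bichromene]-4,4'-dione | O=C1C[C@@H](c2ccc(O)cc2)Oc2cc(O)c(-c3c(O)cc4c(c3O)C(=O)C[C@@H](c3ccc(O)cc3)O4)c(O)c21 | target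

Total step count: 12. Longest linear sequence: 11 steps (steps 1–5 and 7–12); step 6 is a one-step side branch.

Steps most likely to fail

Step 11. What may go wrong: attack of the O1 lone pair on the carbene (oxonium ylide formation followed by a 1,2-shift of the benzyl group) may outrun C–H insertion, or the catalyst may differentiate the two enantiotopic benzylic hydrogens too weakly. The fallback builds ring C the other way round and sets C2 by conjugate addition. Setting out from dialdehyde 9, excess MeMgBr (THF, −78 to 0 °C) should give the bis(1-hydroxyethyl) biphenyldiol F1. MnO2 (CH2Cl2, rt) should then give the bis(2-hydroxyacetophenone) F2, in which the O1 hydroxyls are free. N,N-Dimethylformamide dimethyl acetal (toluene, 90 °C) should give the bis(enaminone) F3, which is cyclised without isolation with p-toluenesulfonic acid to the 6,6'-bichromone F4. A palladium/pyridine-oxazoline-catalysed asymmetric conjugate addition of commercial 4-[(tert-butyldimethylsilyl)oxy]phenylboronic acid to both enone units [Pd(OCOCF3)2, the enantiomer of t-BuPyOx that leads to the 2S series, NH4PF6, H2O, ClCH2CH2Cl, 60 °C] would set C2 and C2'' under catalyst control and come back to the route at 17.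

Step 10. What may go wrong: trifluoroacetylation of the hindered, twisted enolates may stay incomplete, or the silyl ether next to the activated diketone may be lost during the amine/water stage. The fallback does not go through the methyl ketone. Setting out from dialdehyde 12, chlorite oxidation (NaClO2, NaH2PO4, 2-methyl-2-butene, t-BuOH/THF/H2O) should give the dicarboxylic acid F5. 1-Chloro-N,N,2-trimethylprop-1-en-1-amine (CH2Cl2, 0 °C) converts it under neutral conditions into the bis(acid chloride) F6, which is added without isolation to excess ethereal diazomethane at 0 °C (acylation of diazomethane, as in the first stage of an Arndt–Eistert homologation). This comes back to the route at 16 and leaves out steps 8–10.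

Step 5. What may go wrong: delivery of formaldehyde to the ring carbon between the hydroxyl and the bulky silyl ether may be sluggish, or the reaction may stall at the hydroxymethyl stage. The fallback brings in the acetyl group by cross-coupling. Setting out from diol 7, N-iodosuccinimide (CH2Cl2, −40 °C) should iodinate each ring once ortho to the hydroxyl to give the diiodo diol F7. Mitsunobu etherification with 11 (PPh3, DIAD, THF) gives the diiodo bis(benzyl ether) F8. A Stille coupling with tributyl(1-ethoxyvinyl)stannane [Pd(PPh3)4, toluene, 100 °C] gives the bis(1-ethoxyvinyl) compound F9, which is hydrolysed without isolation (1 M HCl, THF, 0 °C, short contact). This comes back to the route at 14 and replaces steps 5 and 7–9.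

Further compounds

F1 | step 11 | 3,3'-bis(1-hydroxyethyl)-2,2',6,6'-tetrakis[(triisopropylsilyl)oxy]-[1,1'-biphenyl]-4,4'-diol, mixture of diastereomers | CC(O)c1c(O)cc(O[Si](C(C)C)(C(C)C)C(C)C)c(-c2c(O[Si](C(C)C)(C(C)C)C(C)C)cc(O)c(C(C)O)c2O[Si](C(C)C)(C(C)C)C(C)C)c1O[Si](C(C)C)(C(C)C)C(C)C
F2 | step 11 | 1,1'-{4,4'-dihydroxy-2,2',6,6'-tetrakis[(triisopropylsilyl)oxy]-[1,1'-biphenyl]-3,3'-diyl}bis(ethan-1-one) | CC(=O)c1c(O)cc(O[Si](C(C)C)(C(C)C)C(C)C)c(-c2c(O[Si](C(C)C)(C(C)C)C(C)C)cc(O)c(C(C)=O)c2O[Si](C(C)C)(C(C)C)C(C)C)c1O[Si](C(C)C)(C(C)C)C(C)C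
F3 | step 11 | (2E,2'E)-1,1'-{4,4'-dihydroxy-2,2',6,6'-tetrakis[(triisopropylsilyl)oxy]-[1,1'-biphenyl]-3,3'-diyl}bis[3-(dimethylamino)prop-2-en-1-one] | CN(C)/C=C/C(=O)c1c(O)cc(O[Si](C(C)C)(C(C)C)C(C)C)c(-c2c(O[Si](C(C)C)(C(C)C)C(C)C)cc(O)c(C(=O)/C=C/N(C)C)c2O[Si](C(C)C)(C(C)C)C(C)C)c1O[Si](C(C)C)(C(C)C)C(C)C
F4 | step 11 | 5,5',7,7'-tetrakis[(triisopropylsilyl)oxy]-4H,4'H-[6,6'-bichromene]-4,4'-dione | O=c1ccoc2cc(O[Si](C(C)C)(C(C)C)C(C)C)c(-c3c(O[Si](C(C)C)(C(C)C)C(C)C)cc4occc(=O)c4c3O[Si](C(C)C)(C(C)C)C(C)C)c(O[Si](C(C)C)(C(C)C)C(C)C)c12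
F5 | step 10 | 4,4'-bis({4-[(tert-butyldimethylsilyl)oxy]benzyl}oxy)-2,2',6,6'-tetrakis[(triisopropylsilyl)oxy]-[1,1'-biphenyl]-3,3'-dicarboxylic acid | OC(=O)c1c(OCc2ccc(O[Si](C)(C)C(C)(C)C)cc2)cc(O[Si](C(C)C)(C(C)C)C(C)C)c(-c2c(O[Si](C(C)C)(C(C)C)C(C)C)cc(OCc3ccc(O[Si](C)(C)C(C)(C)C)cc3)c(C(=O)O)c2O[Si](C(C)C)(C(C)C)C(C)C)c1O[Si](C(C)C)(C(C)C)C(C)C
F6 | step 10 | 4,4'-bis({4-[(tert-butyldimethylsilyl)oxy]benzyl}oxy)-2,2',6,6'-tetrakis[(triisopropylsilyl)oxy]-[1,1'-biphenyl]-3,3'-dicarbonyl dichloride | ClC(=O)c1c(OCc2ccc(O[Si](C)(C)C(C)(C)C)cc2)cc(O[Si](C(C)C)(C(C)C)C(C)C)c(-c2c(O[Si](C(C)C)(C(C)C)C(C)C)cc(OCc3ccc(O[Si](C)(C)C(C)(C)C)cc3)c(C(=O)Cl)c2O[Si](C(C)C)(C(C)C)C(C)C)c1O[Si](C(C)C)(C(C)C)C(C)C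
F7 | step 5 | 3,3'-diiodo-2,2',6,6'-tetrakis[(triisopropylsilyl)oxy]-[1,1'-biphenyl]-4,4'-diol | Oc1cc(O[Si](C(C)C)(C(C)C)C(C)C)c(-c2c(O[Si](C(C)C)(C(C)C)C(C)C)cc(O)c(I)c2O[Si](C(C)C)(C(C)C)C(C)C)c(O[Si](C(C)C)(C(C)C)C(C)C)c1I
F8 | step 5 | 4,4'-bis({4-[(tert-butyldimethylsilyl)oxy]benzyl}oxy)-3,3'-diiodo-2,2',6,6'-tetrakis[(triisopropylsilyl)oxy]-1,1'-biphenyl | Ic1c(OCc2ccc(O[Si](C)(C)C(C)(C)C)cc2)cc(O[Si](C(C)C)(C(C)C)C(C)C)c(-c2c(O[Si](C(C)C)(C(C)C)C(C)C)cc(OCc3ccc(O[Si](C)(C)C(C)(C)C)cc3)c(I)c2O[Si](C(C)C)(C(C)C)C(C)C)c1O[Si](C(C)C)(C(C)C)C(C)C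
F9 | step 5 | 4,4'-bis({4-[(tert-butyldimethylsilyl)oxy]benzyl}oxy)-3,3'-bis(1-ethoxyvinyl)-2,2',6,6'-tetrakis[(triisopropylsilyl)oxy]-1,1'-biphenyl | CCOC(=C)c1c(OCc2ccc(O[Si](C)(C)C(C)(C)C)cc2)cc(O[Si](C(C)C)(C(C)C)C(C)C)c(-c2c(O[Si](C(C)C)(C(C)C)C(C)C)cc(OCc3ccc(O[Si](C)(C)C(C)(C)C)cc3)c(C(=C)OCC)c2O[Si](C(C)C)(C(C)C)C(C)C)c1O[Si](C(C)C)(C(C)C)C(C)C
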